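The constants used here were set for the occasion.

Free catalyst is the worker in these flasks, and how much work it has left can be reckoned by hand before any run.

    starting material + coupling partner + free catalyst → free catalyst + target (k1 = 124 M⁻² s⁻¹, Ea1 = 36.0 kJ mol⁻¹)
    second substrate + coupling partner + free catalyst → free catalyst + second product (k2 = 659 M⁻² s⁻¹, Ea2 = 48.0 kJ mol⁻¹)
    free catalyst → spent catalyst A (k3 = 0.0422 s⁻¹, Ea3 = 109 kJ mol⁻¹)
    2 free catalyst → spent catalyst B (k4 = 15.0 M⁻¹ s⁻¹, Ea4 = 54.0 kJ mol⁻¹)
    (constants at 100 °C)

all flasks: starting material 0.10 M; coupling partner 0.105 M; free catalyst 5.0 mM; time 1.0 min
- spring: second substrate 0.0200 M (fed, over 50 s); temperature 100 °C; all else is in the flask from the start; the feed brings no volume worth counting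
- dusk: second substrate 0.0200 M; temperature 100 °C; everything together at the start
- midnight: second substrate 0.0200 M; everything together at the start at 80 °C, warmed to 100 °C at 50 s
- dawn: second substrate 0.0200 M (fed, over 50 s); the addition at 80 °C, then warmed to 100 °C; the feed brings no volume worth counting

* the best flask by amount of target, in percent of the starting material charged; "all alike" if 1.5 percentage points covers them all (spring / dusk / midnight / dawn / all alike)
* amount of target at the end, in percent of the starting material charged, spring
* amount of target at the end, in percent of the starting material charged, dusk
* amount of target at the end, in percent of the starting material charged, midnight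
* amount of target at the end, in percent of the starting material charged, dawn

Steps 1 and 2 hand the catalyst back, and steps 3 and 4 have no other species on their left, so its decline does not depend on the substrates. Call W the catalyst budget: the rate constant of step 1 times free catalyst, summed over time to the end.

Temperature is the first setting. At 80 °C step 1 keeps 0.518 of its constant, while step 3 keeps 0.137 and step 4 keeps 0.373, so step 1 keeps more of its constant than either step that kills the catalyst. By hand, a cold 50 s leaves 1.09 mM of free catalyst. W is 6.00 M⁻¹ for a hot run and 8.06 M⁻¹ with the cold start, the catalyst budget W that I carry forward.

The feed is the second setting. It does not change W and acts on B̄, the mean coupling partner that the starting material meets. The logarithm of start over left is W times B̄, which is pseudo-first-order in starting material. In dusk, second substrate has a half-life of 2.0 s by step 2 with the other concentrations as charged, much shorter than the 50 s that the feed takes in the fed flasks, so as an estimate I take its whole charge off B̄, and I treat midnight alike. Fed, I take off half of it. Half of what the target has used comes off too.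

B̄ needs the answer, so I go round. For dusk, coupling partner as charged gives 46.8% target; putting that back gives 30.9%, then 34.1%. Starting the others from that last value, spring goes 37.4%, then 36.7%. Midnight goes 42.2%, then 40.3%. Dawn goes 46.6%, then 43.9%. I commit to the last of each, with dawn best.

The forecast also names dawn, with 38.5% for spring, 34.7% for dusk, 41.4% for midnight and 44.7% for dawn, each above mine. Its ground is that the feed “puts the cool, dosed flask ahead and the hot, all-at-once flask last”.

The flasks give 38.4% for spring, 34.8% for dusk, 41.4% for midnight and 44.8% for dawn, so dawn is best. Against dusk, the cold start of midnight adds 6.6 percentage points and the feed of spring adds 3.6 points. Dawn's 55.2% of starting material left, read through W, means a B̄ of 0.0737 M. The neighbour of dawn charged with 0.025 M of starting material ends with 11.3% free catalyst, as dawn does, so I keep W. Its coupling partner ends at 74.2% of charge, and the mean of start and end is a B̄ of 0.0915 M. W times that B̄ reckons 47.8% of its starting material left, and the flask holds 47.4%.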